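Readings and results are simulated with made-up constants; noise was put on by code.

- If I charge 0.10 M of starting material and want intermediate C to lead, I must decide whether to stop at 50 min or leave the flask until 100 min. That decision hangs on how much material is still upstream at the later time.

| flask | starting material | remark | time |
|---|---|---|---|
| north-west | 0.050 M | run made earlier |  |
| north | 0.075 M | run made earlier |  |
| dusk | 0.10 M |  | 50 min |
| dawn | 0.10 M |  | 100 min |

| run | time / min | starting material / % | intermediate B / % | intermediate A / % | intermediate C / % | target / % |
|---|---|---|---|---|---|---|
| north-west | 4.00 | 82 | 3 | 13 | 1 | 0 |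
| north-west | 6.00 | 77 | 5 | 21 | 1 | 0 |
| north-west | 10.0 | 62 | 10 | 24 | 7 | 2 |
| north-west | 15.0 | 50 | 10 | 31 | 11 | 2 |
| north-west | 20.0 | 44 | 17 | 33 | 11 | 2 |
| north-west | 30.0 | 25 | 12 | 39 | 23 | 3 |
| north-west | 50.0 | 17 | 13 | 31 | 43 | 2 |
| north | 4.00 | 85 | 4 | 11 | 0 | 0 |
| north | 6.00 | 78 | 6 | 15 | 1 | 3 |
| north | 10.0 | 62 | 7 | 21 | 7 | 0 |
| north | 15.0 | 53 | 10 | 31 | 11 | 0 |
| north | 20.0 | 39 | 12 | 34 | 13 | 0 |
| north | 30.0 | 27 | 12 | 36 | 24 | 3 |
| north | 50.0 | 14 | 12 | 30 | 44 | 3 |

(scatter of a reading: 2 percentage points)

- which of these there is most of at the end, counted by the starting material in it, dusk (intermediate C / intermediate B / starting material / target / intermediate A)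
- which of these there is most of at the end, counted by the starting material in it, dawn (intermediate C / intermediate B / starting material / target / intermediate A)
- how much there is at the end of the one of these that leads, in percent of the starting material charged: dusk
- how much there is at the end of the one of these that leads, in percent of the starting material charged: dawn

- a reading or a percentage of target counts all its forms, free or not

- The two earlier runs agree within the scatter of 2 percentage points: at 50.0 min, intermediate C reads 43% in the north-west run and 44% in the north run. I therefore carry their percentages over to 0.10 M, so dusk should show intermediate C leading at about 43.5%, with intermediate A near 30.5%.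
- For dawn, I count starting material and intermediate B as one store, P. Between 30.0 min and 50.0 min the means of the two runs for starting material fall from 26.0% to 15.5%, while those for intermediate B read 12.0% and 12.5%, flat within the scatter, so the fall of P in these readings is the fall of starting material.
- Averaged over both runs, P reads 38.0% at 30.0 min and 28.0% at 50.0 min. That gives the store time constant τ, the time for P to fall by a factor e in an apparent first-order decay: 65.5 min.
- So P should stand at 13.0% at 100 min.
- Intermediate C rises between 15.0 min and 50.0 min at a pace that gives intermediate A a drain time constant of 35.5 min. With P feeding it, intermediate A comes to 14.8%.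
- Taking target at its reading of 2.50%, the balance leaves intermediate C at 69.6% in dawn. I would leave the flask until 100 min.
- The forecast gives intermediate C at 44% for dusk and intermediate C at 73% for dawn, reckoning that “the starting material + B pool falls from about 27% at 50 min to about 8% at 100 min”, which differs from my 13.0% and 69.6%.
- The flasks give intermediate C at 41.8% in dusk and intermediate C at 65.5% in dawn, which is below my reckoning.

    starting material → intermediate A (k = 0.0360 min⁻¹)
    starting material ⇌ intermediate B (K = 1.10, k = 0.0110 min⁻¹)
    intermediate B → target (k = 0.00550 min⁻¹)
    intermediate A ⇌ intermediate C (K = 7.20, k = 0.0320 min⁻¹)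
    crystals ⇌ target, rate k5*(cs5 - [target]) while solid is left; crystals form when [target] > cs5 (solubility = 34.0 mM, k = 0.220 min⁻¹)
    target ⇌ isomer of the product (K = 1.20, k = 0.0150 min⁻¹)
    starting material → decomposition product (k = 6.00 × 10⁻⁵ min⁻¹)

- In dawn the store holds 11.3% at 100 min, a half-life of 43.1 min over the last stretch, about twice the 22 min forward half-life of intermediate A turning into intermediate C, so the store empties more slowly than that step passes material on. Carried to the neighbouring flask, dusk left until 3.0 h, τ = 65.5 min gives 3.85%, and that flask holds 4.07%.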